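**Strategy.** Ring C is opened at the bond joining the ethyl-bearing CH to the CH that rings B and C share. The ethyl group and the ring B methylene on these neighbouring ring C carbons are cis, as in a cis-2-vinylcyclopentanecarboxylic acid. That acid is made in one operation by an Ireland–Claisen shift across a nine-membered (Z)-allylic lactone, which forms the ring C bond, sets both centres and leaves a carboxyl for ring B and a vinyl for the ethyl group. The precursor is a spiro N-Boc pyrrolidine whose quaternary carbon carries the acyl arm of the macrolactone and the O-silylated hydroxy(methyl) lactone D, cis-fused to the nine-membered ring; ring E is masked as a silyloxymethyl group.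

Key step: step 20

Remarks on the chemistry (one line each):
- Labels: Cq = quaternary carbon common to rings A, B and C; Cβ = ring C/D fusion carbon bonded to Cq; Cγ = oxygen-bearing ring C/D fusion carbon; Cα = lactone D carbon bearing CH3 and OH.
- Assumption: carbon nucleophiles add to the 2,5-disubstituted 1-pyrroline 8 on the face opposite the C2 silyloxymethyl group, so the group added last ends trans to it.
- The primary alcohol is carried as a TBDPS ether (it must survive CF3CO2H) and the tertiary alcohol as a TBS ether.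
- The silyloxy-bearing carbon Cα in 12–19 is drawn as the expected anti-aldol isomer; its configuration is immaterial because step 14 passes through the planar enolate.
- In step 20 the base is added to the lactone in the presence of Me3SiCl, because the enolate carries the carbamate nitrogen on its β-carbon and could otherwise eliminate it.

Step 1
Reactants: 1 (S)-5-(hydroxymethyl)pyrrolidin-2-one
Product: 2 O-TBDPS lactam
Conditions: TBDPSCl, imidazole, DMF, rt
Reagents that add atoms: tert-butyl(chloro)diphenylsilane, CC(C)(C)[Si](Cl)(c1ccccc1)c1ccccc1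
Why: Imidazole-promoted silylation of the primary alcohol; the acid-stable silyl ether is chosen to survive steps 4 and 25 and the stereocentre is untouched.

Step 2
Reactants: 2 O-TBDPS lactam
Product: 3 N-Boc lactam
Conditions: Boc2O, Et3N, DMAP (cat.), MeCN, rt
Reagents that add atoms: di-tert-butyl dicarbonate, CC(C)(C)OC(=O)OC(=O)OC(C)(C)C
Why: DMAP-catalysed N-acylation of the lactam activates the ring carbonyl for mono-addition of an organometallic reagent.

Step 3
Reactants: 3 N-Boc lactam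
Product: 4 N-Boc amino methyl ketone
Conditions: MeMgBr, THF, −78 °C
Reagents that add atoms: methylmagnesium bromide, C[Mg]Br
Why: Grignard addition to an N-acyl lactam stops at the ring-opened ketone because the tetrahedral adduct collapses to the carbamate anion.

Step 4
Reactants: 4 N-Boc amino methyl ketone
Product: 6 2-methyl-1-pyrroline, via amino ketone 5 (not isolated)
Conditions: CF3CO2H, CH2Cl2, 0 °C to rt; then aq. NaHCO3
Reagents that add atoms: none
Why: Acidolysis of the carbamate followed by intramolecular condensation of the amine with the ketone gives the five-membered cyclic ketimine without touching the stereocentre.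

Step 5
Reactants: 6 2-methyl-1-pyrroline
Product: 8 2-[2-(4-methoxybenzyloxy)ethyl]-1-pyrroline, via lithium aza-enolate 7 (not isolated)
Conditions: LiN(iPr)2, THF, −78 °C; then PMBOCH2Cl, −78 °C
Reagents that add atoms: 4-methoxybenzyl chloromethyl ether, COc1ccc(COCCl)cc1
Why: Kinetic metalation of the ketimine at the exocyclic methyl group, which lies on the side of the nitrogen lone pair, and C-alkylation of the aza-enolate install the oxygenated two-carbon arm that becomes the macrolactone acyl unit.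

Step 6
Reactants: 8 2-[2-(4-methoxybenzyloxy)ethyl]-1-pyrroline
Product: 9 2-allyl-2-(oxyethyl)pyrrolidine
Conditions: CH2=CHCH2MgBr, Et2O/THF, −78 to 0 °C
Reagents that add atoms: allylmagnesium bromide, C=CC[Mg]Br
Why: 1,2-Addition of an allyl Grignard reagent to a cyclic ketimine creates Cq; attack on the C=N face opposite the silyloxymethyl group puts the allyl group (future lactone D arm) trans and the oxyethyl arm cis to it, as the target requires.

Step 7
Reactants: 9 2-allyl-2-(oxyethyl)pyrrolidine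
Product: 10 N-Boc pyrrolidine
Conditions: Boc2O, Et3N, DMAP (cat.), MeCN, 60 °C
Reagents that add atoms: di-tert-butyl dicarbonate, CC(C)(C)OC(=O)OC(=O)OC(C)(C)C
Why: Carbamate formation on the hindered secondary amine, driven by heating, masks nitrogen before any carbonyl group is present.

Step 8
Reactants: 10 N-Boc pyrrolidine
Product: 11 aldehyde
Conditions: OsO4 (cat.), NaIO4, 2,6-lutidine, dioxane/H2O, rt
Reagents that add atoms: sodium periodate, [Na+].[O-]I(=O)(=O)=O
Why: Lemieux–Johnson cleavage (catalytic dihydroxylation, periodate scission) turns the terminal alkene into the aldehyde and spares the electron-rich PMB ether that ozone could attack.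

Step 9
Reactants: 11 aldehyde
Product: 12 aldol adduct
Conditions: ethyl glyoxylate (polymer form in toluene), (R)-α,α-bis[3,5-bis(trifluoromethyl)phenyl]pyrrolidin-2-ylmethanol (10 mol %), MeCN/H2O, rt
Reagents that add atoms: ethyl glyoxylate, CCOC(=O)C=O
Why: Amine-catalysed direct cross-aldol addition (enamine catalysis) to the non-enolisable glyoxylate; the (R)-configured hydrogen-bond-donor catalyst is expected, as in proline-type enamine aldol reactions, to give the (R) centre at Cβ, while the new carbinol centre is erased in step 14.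

Step 10
Reactants: 12 aldol adduct
Product: 13 silyl ether aldehyde
Conditions: TBSOTf, 2,6-lutidine, CH2Cl2, −78 °C
Reagents that add atoms: tert-butyldimethylsilyl trifluoromethanesulfonate, CC(C)(C)[Si](C)(C)OS(=O)(=O)C(F)(F)F
Why: Low-temperature silylation of the aldol hydroxyl group blocks retro-aldol cleavage and installs the silyl ether that ends on the tertiary alcohol.

Step 11
Reactants: 13 silyl ether aldehyde; 14 tert-butyldimethyl(prop-2-yn-1-yloxy)silane
Product: 16 propargylic alcohols (both carbinol epimers), via lithium acetylide 15 (not isolated)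
Conditions: 14, nBuLi, THF, −78 °C; then 13, −78 °C; AcOH quench at −78 °C
Reagents that add atoms: none
Why: 1,2-Addition of a lithium acetylide to the aldehyde is faster than enolisation or attack on the hindered α-silyloxy ester; both epimers serve because the centre is reset in steps 12 and 13, and the cold acidic quench prevents lactonisation.

Step 12
Reactants: 16 propargylic alcohols
Product: 17 ynone
Conditions: Dess–Martin periodinane, NaHCO3, CH2Cl2, 0 °C
Reagents that add atoms: none
Why: Buffered Dess–Martin oxidation gives the ynone without epimerising the adjacent Cβ centre.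

Step 13
Reactants: 17 ynone
Product: 19 lactone D with hydrogen on Cα, via hydroxy ester 18 (not isolated)
Conditions: (S)-2-methyl-CBS-oxazaborolidine (20 mol %), BH3·SMe2, THF, −30 °C; MeOH; then pyridinium p-toluenesulfonate, toluene, 50 °C
Reagents that add atoms: none
Why: Corey–Bakshi–Shibata reduction is catalyst-controlled, the slim alkynyl group acting as the small and the branched Cβ as the large substituent, so the (S) catalyst should give the (S) carbinol at Cγ; mild acid then closes γ-lactone D by 5-exo-trig acyl substitution.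

Step 14
Reactants: 19 lactone D with hydrogen on Cα
Product: 21 methylated lactone D, via lithium enolate 20 (not isolated)
Conditions: LiN(iPr)2, THF, −78 °C; then MeI, DMPU, −78 to −40 °C
Reagents that add atoms: iodomethane, CI
Why: Alkylation of an α-silyloxy γ-lactone enolate; methyl iodide approaches the face opposite the bulky pyrrolidine on Cβ and the alkynyl group on Cγ, which sets the quaternary Cα with methyl trans and silyloxy cis to Cq.

Step 15
Reactants: 21 methylated lactone D
Product: 22 (Z)-alkene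
Conditions: H2 (1 atm), Pd/CaCO3 poisoned with Pb(OAc)2, quinoline, EtOAc, rt
Reagents that add atoms: none
Why: Lindlar semihydrogenation adds hydrogen syn to the alkyne and stops at the (Z)-alkene needed for the boat array of step 20.

Step 16
Reactants: 22 (Z)-alkene
Product: 23 primary alcohol
Conditions: DDQ, CH2Cl2/pH 7 buffer, 0 °C
Reagents that add atoms: none
Why: Oxidative cleavage of the 4-methoxybenzyl ether (hydride abstraction, hydrolysis of the hemiacetal) frees only the alcohol of the acyl arm; silyl ethers, carbamate, lactone and alkene are inert.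

Step 17
Reactants: 23 primary alcohol
Product: 25 carboxylic acid, via aldehyde 24 (not isolated)
Conditions: TEMPO (cat.), PhI(OAc)2, MeCN/H2O, rt
Reagents that add atoms: water, O
Why: Nitroxyl-catalysed oxidation takes the primary alcohol through the aldehyde hydrate to the acid without touching the (Z)-alkene or the silyl ethers.

Step 18
Reactants: 25 carboxylic acid
Product: 26 seco acid
Conditions: HF·pyridine, pyridine, THF, 0 °C
Reagents that add atoms: none
Why: Buffered fluoride-mediated desilylation removes the unhindered primary allylic TBS ether much faster than the primary TBDPS ether or the hindered tertiary TBS ether.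

Step 19
Reactants: 26 seco acid
Product: 28 nine-membered (Z)-alkenyl lactone, via mixed anhydride 27 (not isolated)
Conditions: 2,4,6-Cl3C6H2COCl, Et3N, THF, rt; then slow addition to DMAP, toluene, 80 °C, high dilution
Reagents that add atoms: none
Why: Yamaguchi macrolactonisation; closure of the nine-membered ring is helped by the (Z)-alkene, the quaternary Cq and the cis relation of the two chains on lactone D, which hold acid and allylic alcohol on one side.

Step 20
Reactants: 28 nine-membered (Z)-alkenyl lactone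
Product: 32 cis-2-vinylcyclopentanecarboxylic acid bearing rings A/C/D, via lithium enolate 29 (not isolated), via silyl ketene acetal 30 (not isolated), via trimethylsilyl ester 31 (not isolated)
Conditions: LiN(iPr)2 added to 28 and Me3SiCl/Et3N, THF, −100 to −78 °C; then toluene, 60 °C; aq. citric acid
Reagents that add atoms: none
Why: The base removes an α-hydrogen of the macrolactone while Me3SiCl silylates enolate 29 at once to the endocyclic ketene acetal 30, which undergoes a suprafacial [3,3] shift across the ring: the bond between the acetal α-carbon and the far alkene carbon forms as the allylic C–O bond breaks, and hydrolysis of silyl ester 31 gives the acid. The closest known reaction type is the ester-enolate (Ireland–) Claisen ring contraction of medium-ring alkenyl lactones. Ring C closes transannularly, a 5-exo attack of the α-carbon on the alkene with allylic transposition, and the nine-membered ring allows only a boat-like six-atom array. That boat, with the (Z)-alkene and the ring-locked ketene acetal, places vinyl and carboxyl cis on the two new centres, and their face is set by the cis-fused lactone D, the six-atom array adding on the convex face of the forming bicyclo[3.3.0] unit, anti to the lactone oxygen. The step needs site-selective enolisation and survival of the enolate: lactone D has no α-hydrogen, and in situ silylation at −100 °C outruns loss of the β-carbamate nitrogen.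

Step 21
Reactants: 32 cis-2-vinylcyclopentanecarboxylic acid
Product: 34 primary alcohol, via mixed carbonic anhydride 33 (not isolated)
Conditions: iBuOCOCl, N-methylmorpholine, THF, −15 °C; then NaBH4, H2O, 0 °C
Reagents that add atoms: none
Why: Reduction of the acid through its mixed carbonic anhydride with NaBH4 is chemoselective; borane is avoided because of the vinyl group and the hindered lactone D is not reduced at 0 °C.

Step 22
Reactants: 34 primary alcohol
Product: 35 aldehyde
Conditions: Dess–Martin periodinane, NaHCO3, CH2Cl2, 0 °C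
Reagents that add atoms: none
Why: Buffered Dess–Martin oxidation gives the aldehyde without epimerising its cis-configured α-carbon.

Step 23
Reactants: 35 aldehyde; 36 [2-(1,3-dioxolan-2-yl)ethyl]triphenylphosphonium bromide
Product: 38 (Z)-alkenyl dioxolane, via phosphorus ylide 37 (not isolated)
Conditions: 36, KN(SiMe3)2, THF, −78 to 0 °C; then 35, −78 °C to rt
Reagents that add atoms: none
Why: Wittig olefination with a non-stabilised ylide adds the three remaining carbons of ring B, the last one at the aldehyde level as its acetal; the alkene geometry is irrelevant because it is hydrogenated next.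

Step 24
Reactants: 38 (Z)-alkenyl dioxolane
Product: 39 saturated ethyl compound
Conditions: H2 (1 atm), Pd/C, EtOAc, rt
Reagents that add atoms: none
Why: Heterogeneous hydrogenation saturates the vinyl group to the ethyl group and the chain alkene in one operation without creating a stereocentre.

Step 25
Reactants: 39 saturated ethyl compound
Product: 42 tetracyclic amine (rings A to D), via amino aldehyde 40 (not isolated), via iminium ion 41 (not isolated)
Conditions: CF3CO2H, H2O, CH2Cl2, 0 °C to rt; concentrate; NaBH(OAc)3, ClCH2CH2Cl, rt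
Reagents that add atoms: none
Why: Acid removes the Boc group and hydrolyses the dioxolane, the secondary amine condenses with the aldehyde (7-exo-trig) to a cyclic iminium ion, and hydride reduction completes the intramolecular reductive amination that closes azepane ring B; nitrogen cannot attack lactone D because it lies on the opposite face of ring C.

Step 26
Reactants: 42 tetracyclic amine
Product: 43 diol
Conditions: HF·pyridine, THF, rt
Reagents that add atoms: none
Why: Fluoride-mediated cleavage of both silyl ethers releases the tertiary alcohol of the target and the primary alcohol needed for ring E.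

Step 27
Reactants: 43 diol
Product: 44 amino aldehyde
Conditions: (COCl)2, Me2SO, CH2Cl2, −78 °C; then Et3N
Reagents that add atoms: none
Why: Swern oxidation converts the primary alcohol into the α-amino aldehyde at low temperature without epimerisation; the tertiary alcohol cannot be oxidised and the aldehyde is used at once.

Step 28
Reactants: 44 amino aldehyde; 45 ethyl 2-(bromomethyl)acrylate
Product: 48 α-methylene lactone, via allylzinc bromide 46 (not isolated), via hydroxy ester 47 (not isolated)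
Conditions: Zn dust, THF, 50 °C; aq. NH4Cl
Reagents that add atoms: none
Why: Zinc-mediated Barbier allylation followed by lactonisation of the zinc alkoxide builds the α-methylene-γ-butyrolactone; chelation of zinc between the aldehyde oxygen and the ring nitrogen (Cram chelate) directs attack past the hydrogen of the α-carbon and sets the new carbinol centre syn to nitrogen.

Step 29
Reactants: 48 α-methylene lactone
Product: 49 CNP0260919.4
Conditions: H2 (1 atm), Pd/C, MeOH, rt
Reagents that add atoms: none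
Why: Heterogeneous hydrogenation of the exocyclic alkene from the lactone face opposite the γ-substituent places the new methyl group cis to it and completes ring E.

**Compound list**

1 | (S)-5-(hydroxymethyl)pyrrolidin-2-one | O=C1CC[C@@H](CO)N1 | starting material
2 | (S)-5-[(tert-butyldiphenylsilyloxy)methyl]pyrrolidin-2-one | O=C1CC[C@@H](CO[Si](c2ccccc2)(c3ccccc3)C(C)(C)C)N1 | intermediate
3 | tert-butyl (S)-2-[(tert-butyldiphenylsilyloxy)methyl]-5-oxopyrrolidine-1-carboxylate | O=C1CC[C@@H](CO[Si](c2ccccc2)(c3ccccc3)C(C)(C)C)N1C(=O)OC(C)(C)C | intermediate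
4 | tert-butyl N-[(2S)-1-(tert-butyldiphenylsilyloxy)-5-oxohexan-2-yl]carbamate | CC(=O)CC[C@@H](CO[Si](c1ccccc1)(c2ccccc2)C(C)(C)C)NC(=O)OC(C)(C)C | intermediate
5 | (5S)-5-amino-6-(tert-butyldiphenylsilyloxy)hexan-2-one | CC(=O)CC[C@@H](CO[Si](c1ccccc1)(c2ccccc2)C(C)(C)C)N | intermediate (not isolated)
6 | (2S)-2-[(tert-butyldiphenylsilyloxy)methyl]-5-methyl-3,4-dihydro-2H-pyrrole | CC1=N[C@H](CO[Si](c2ccccc2)(c3ccccc3)C(C)(C)C)CC1 | intermediate
7 | N-lithio aza-enolate of 6 (exocyclic methylene) | C=C1CC[C@@H](CO[Si](c2ccccc2)(c3ccccc3)C(C)(C)C)N1[Li] | intermediate (not isolated)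
8 | (2S)-2-[(tert-butyldiphenylsilyloxy)methyl]-5-[2-(4-methoxybenzyloxy)ethyl]-3,4-dihydro-2H-pyrrole | COc1ccc(COCCC2=N[C@H](CO[Si](c3ccccc3)(c4ccccc4)C(C)(C)C)CC2)cc1 | intermediate
9 | (2S,5S)-2-allyl-2-[2-(4-methoxybenzyloxy)ethyl]-5-[(tert-butyldiphenylsilyloxy)methyl]pyrrolidine (allyl trans, oxyethyl arm cis to CH2OSi) | COc1ccc(COCC[C@]2(CC[C@@H](CO[Si](c3ccccc3)(c4ccccc4)C(C)(C)C)N2)CC=C)cc1 | intermediate
10 | N-Boc derivative of 9 | COc1ccc(COCC[C@]2(CC[C@@H](CO[Si](c3ccccc3)(c4ccccc4)C(C)(C)C)N2C(=O)OC(C)(C)C)CC=C)cc1 | intermediate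
11 | aldehyde: 10 with the allyl group cut to CH2CHO | COc1ccc(COCC[C@]2(CC[C@@H](CO[Si](c3ccccc3)(c4ccccc4)C(C)(C)C)N2C(=O)OC(C)(C)C)CC=O)cc1 | intermediate
12 | anti-aldol adduct: 11 bearing CH(OH)CO2Et on the aldehyde α-carbon Cβ, (R) at Cβ | COc1ccc(COCC[C@]2(CC[C@@H](CO[Si](c3ccccc3)(c4ccccc4)C(C)(C)C)N2C(=O)OC(C)(C)C)[C@@H](C=O)[C@H](O)C(=O)OCC)cc1 | intermediate
13 | O-TBS ether of 12 | COc1ccc(COCC[C@]2(CC[C@@H](CO[Si](c3ccccc3)(c4ccccc4)C(C)(C)C)N2C(=O)OC(C)(C)C)[C@@H](C=O)[C@H](O[Si](C)(C)C(C)(C)C)C(=O)OCC)cc1 | intermediate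
14 | tert-butyldimethyl(prop-2-yn-1-yloxy)silane | C#CCO[Si](C)(C)C(C)(C)C | starting material
15 | lithium acetylide of 14 | [Li]C#CCO[Si](C)(C)C(C)(C)C | intermediate (not isolated)
16 | propargylic alcohols from 13 and 15 (both epimers at the new carbinol carbon) | COc1ccc(COCC[C@]2(CC[C@@H](CO[Si](c3ccccc3)(c4ccccc4)C(C)(C)C)N2C(=O)OC(C)(C)C)[C@@H](C(O)C#CCO[Si](C)(C)C(C)(C)C)[C@H](O[Si](C)(C)C(C)(C)C)C(=O)OCC)cc1 | intermediate
17 | ynone (ketone at Cγ) | COc1ccc(COCC[C@]2(CC[C@@H](CO[Si](c3ccccc3)(c4ccccc4)C(C)(C)C)N2C(=O)OC(C)(C)C)[C@@H](C(=O)C#CCO[Si](C)(C)C(C)(C)C)[C@H](O[Si](C)(C)C(C)(C)C)C(=O)OCC)cc1 | intermediate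
18 | (S)-propargylic alcohol hydroxy ester | COc1ccc(COCC[C@]2(CC[C@@H](CO[Si](c3ccccc3)(c4ccccc4)C(C)(C)C)N2C(=O)OC(C)(C)C)[C@@H]([C@H](O)C#CCO[Si](C)(C)C(C)(C)C)[C@H](O[Si](C)(C)C(C)(C)C)C(=O)OCC)cc1 | intermediate (not isolated)
19 | lactone D with H on Cα: pyrrolidinyl (Cβ), alkynyl (Cγ) and OTBS (Cα) all cis | COc1ccc(COCC[C@]2(CC[C@@H](CO[Si](c3ccccc3)(c4ccccc4)C(C)(C)C)N2C(=O)OC(C)(C)C)[C@@H]5[C@H](O[Si](C)(C)C(C)(C)C)C(=O)O[C@@H]5C#CCO[Si](C)(C)C(C)(C)C)cc1 | intermediate
20 | lithium enolate of 19 | COc1ccc(COCC[C@]2(CC[C@@H](CO[Si](c3ccccc3)(c4ccccc4)C(C)(C)C)N2C(=O)OC(C)(C)C)[C@@H]5C(O[Si](C)(C)C(C)(C)C)=C(O[Li])O[C@@H]5C#CCO[Si](C)(C)C(C)(C)C)cc1 | intermediate (not isolated)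
21 | methylated lactone D: CH3 trans, OTBS cis to the pyrrolidine | COc1ccc(COCC[C@]2(CC[C@@H](CO[Si](c3ccccc3)(c4ccccc4)C(C)(C)C)N2C(=O)OC(C)(C)C)[C@@H]5[C@](C)(O[Si](C)(C)C(C)(C)C)C(=O)O[C@@H]5C#CCO[Si](C)(C)C(C)(C)C)cc1 | intermediate
22 | (Z)-alkene from 21 | COc1ccc(COCC[C@]2(CC[C@@H](CO[Si](c3ccccc3)(c4ccccc4)C(C)(C)C)N2C(=O)OC(C)(C)C)[C@@H]5[C@](C)(O[Si](C)(C)C(C)(C)C)C(=O)O[C@@H]5/C=C\CO[Si](C)(C)C(C)(C)C)cc1 | intermediate
23 | primary alcohol (2-hydroxyethyl arm on Cq) | OCC[C@]2(CC[C@@H](CO[Si](c3ccccc3)(c4ccccc4)C(C)(C)C)N2C(=O)OC(C)(C)C)[C@@H]5[C@](C)(O[Si](C)(C)C(C)(C)C)C(=O)O[C@@H]5/C=C\CO[Si](C)(C)C(C)(C)C | intermediate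
24 | aldehyde (2-oxoethyl arm on Cq) | O=CC[C@]2(CC[C@@H](CO[Si](c3ccccc3)(c4ccccc4)C(C)(C)C)N2C(=O)OC(C)(C)C)[C@@H]5[C@](C)(O[Si](C)(C)C(C)(C)C)C(=O)O[C@@H]5/C=C\CO[Si](C)(C)C(C)(C)C | intermediate (not isolated)
25 | carboxylic acid (carboxymethyl arm on Cq) | OC(=O)C[C@]2(CC[C@@H](CO[Si](c3ccccc3)(c4ccccc4)C(C)(C)C)N2C(=O)OC(C)(C)C)[C@@H]5[C@](C)(O[Si](C)(C)C(C)(C)C)C(=O)O[C@@H]5/C=C\CO[Si](C)(C)C(C)(C)C | intermediate
26 | seco acid with free (Z)-allylic alcohol | OC(=O)C[C@]2(CC[C@@H](CO[Si](c3ccccc3)(c4ccccc4)C(C)(C)C)N2C(=O)OC(C)(C)C)[C@@H]5[C@](C)(O[Si](C)(C)C(C)(C)C)C(=O)O[C@@H]5/C=C\CO | intermediate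
27 | mixed anhydride of 26 with 2,4,6-trichlorobenzoic acid | O=C(OC(=O)C[C@]2(CC[C@@H](CO[Si](c3ccccc3)(c4ccccc4)C(C)(C)C)N2C(=O)OC(C)(C)C)[C@@H]5[C@](C)(O[Si](C)(C)C(C)(C)C)C(=O)O[C@@H]5/C=C\CO)c1c(Cl)cc(Cl)cc1Cl | intermediate (not isolated)
28 | spiro N-Boc pyrrolidine nine-membered (Z)-alkenyl lactone cis-fused to O-TBS lactone D | O=C1C[C@]2(CC[C@@H](CO[Si](c3ccccc3)(c4ccccc4)C(C)(C)C)N2C(=O)OC(C)(C)C)[C@@H]5[C@](C)(O[Si](C)(C)C(C)(C)C)C(=O)O[C@@H]5/C=C\CO1 | intermediate (precursor of the key step)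
29 | lithium enolate of 28 | [Li]O/C1=C/[C@]2(CC[C@@H](CO[Si](c3ccccc3)(c4ccccc4)C(C)(C)C)N2C(=O)OC(C)(C)C)[C@@H]5[C@](C)(O[Si](C)(C)C(C)(C)C)C(=O)O[C@@H]5/C=C\CO1 | intermediate (not isolated)
30 | trimethylsilyl ketene acetal of 28 | C[Si](C)(C)O/C1=C/[C@]2(CC[C@@H](CO[Si](c3ccccc3)(c4ccccc4)C(C)(C)C)N2C(=O)OC(C)(C)C)[C@@H]5[C@](C)(O[Si](C)(C)C(C)(C)C)C(=O)O[C@@H]5/C=C\CO1 | intermediate (not isolated)
31 | trimethylsilyl ester of 32 | C=C[C@@H]1[C@H]2OC(=O)[C@@](C)(O[Si](C)(C)C(C)(C)C)[C@H]2[C@@]3(CC[C@@H](CO[Si](c4ccccc4)(c5ccccc5)C(C)(C)C)N3C(=O)OC(C)(C)C)[C@@H]1C(=O)O[Si](C)(C)C | intermediate (not isolated)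
32 | cis-2-vinylcyclopentanecarboxylic acid with rings A, C and D (vinyl and CO2H cis, anti to the lactone oxygen) | C=C[C@@H]1[C@H]2OC(=O)[C@@](C)(O[Si](C)(C)C(C)(C)C)[C@H]2[C@@]3(CC[C@@H](CO[Si](c4ccccc4)(c5ccccc5)C(C)(C)C)N3C(=O)OC(C)(C)C)[C@@H]1C(=O)O | intermediate (product of the key step)
33 | isobutyl mixed carbonic anhydride of 32 | C=C[C@@H]1[C@H]2OC(=O)[C@@](C)(O[Si](C)(C)C(C)(C)C)[C@H]2[C@@]3(CC[C@@H](CO[Si](c4ccccc4)(c5ccccc5)C(C)(C)C)N3C(=O)OC(C)(C)C)[C@@H]1C(=O)OC(=O)OCC(C)C | intermediate (not isolated)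
34 | primary alcohol (CH2OH in place of CO2H) | C=C[C@@H]1[C@H]2OC(=O)[C@@](C)(O[Si](C)(C)C(C)(C)C)[C@H]2[C@@]3(CC[C@@H](CO[Si](c4ccccc4)(c5ccccc5)C(C)(C)C)N3C(=O)OC(C)(C)C)[C@@H]1CO | intermediate
35 | aldehyde (CHO in place of CO2H) | C=C[C@@H]1[C@H]2OC(=O)[C@@](C)(O[Si](C)(C)C(C)(C)C)[C@H]2[C@@]3(CC[C@@H](CO[Si](c4ccccc4)(c5ccccc5)C(C)(C)C)N3C(=O)OC(C)(C)C)[C@@H]1C=O | intermediate
36 | [2-(1,3-dioxolan-2-yl)ethyl]triphenylphosphonium bromide | [Br-].C1COC(CC[P+](c2ccccc2)(c3ccccc3)c4ccccc4)O1 | starting material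
37 | ylide of 36 | C1COC(CC=P(c2ccccc2)(c3ccccc3)c4ccccc4)O1 | intermediate (not isolated)
38 | (Z)-4-(1,3-dioxolan-2-yl)but-1-enyl compound | C=C[C@@H]1[C@H]2OC(=O)[C@@](C)(O[Si](C)(C)C(C)(C)C)[C@H]2[C@@]3(CC[C@@H](CO[Si](c4ccccc4)(c5ccccc5)C(C)(C)C)N3C(=O)OC(C)(C)C)[C@@H]1/C=C\CC6OCCO6 | intermediate
39 | ethyl compound with saturated 4-(1,3-dioxolan-2-yl)butyl chain | CC[C@@H]1[C@H]2OC(=O)[C@@](C)(O[Si](C)(C)C(C)(C)C)[C@H]2[C@@]3(CC[C@@H](CO[Si](c4ccccc4)(c5ccccc5)C(C)(C)C)N3C(=O)OC(C)(C)C)[C@@H]1CCCC6OCCO6 | intermediate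
40 | secondary amine with 5-oxopentyl chain | CC[C@@H]1[C@H]2OC(=O)[C@@](C)(O[Si](C)(C)C(C)(C)C)[C@H]2[C@@]3(CC[C@@H](CO[Si](c4ccccc4)(c5ccccc5)C(C)(C)C)N3)[C@@H]1CCCC=O | intermediate (not isolated)
41 | seven-membered cyclic iminium trifluoroacetate | CC[C@@H]1[C@H]2OC(=O)[C@@](C)(O[Si](C)(C)C(C)(C)C)[C@H]2[C@]23CC[C@@H](CO[Si](c4ccccc4)(c5ccccc5)C(C)(C)C)[N+]2=CCCC[C@H]13.[O-]C(=O)C(F)(F)F | intermediate (not isolated)
42 | tetracyclic amine (rings A to D) with O-TBS and CH2OTBDPS | CC[C@@H]1[C@H]2OC(=O)[C@@](C)(O[Si](C)(C)C(C)(C)C)[C@H]2[C@]23CC[C@@H](CO[Si](c4ccccc4)(c5ccccc5)C(C)(C)C)N2CCCC[C@H]13 | intermediate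
43 | diol (tertiary OH and CH2OH) | CC[C@@H]1[C@H]2OC(=O)[C@@](C)(O)[C@H]2[C@]23CC[C@@H](CO)N2CCCC[C@H]13 | intermediate
44 | α-amino aldehyde | CC[C@@H]1[C@H]2OC(=O)[C@@](C)(O)[C@H]2[C@]23CC[C@@H](C=O)N2CCCC[C@H]13 | intermediate
45 | ethyl 2-(bromomethyl)acrylate | CCOC(=O)C(=C)CBr | starting material
46 | [2-(ethoxycarbonyl)allyl]zinc bromide | CCOC(=O)C(=C)C[Zn]Br | intermediate (not isolated)
47 | homoallylic alcohol (hydroxy ester) | CC[C@@H]1[C@H]2OC(=O)[C@@](C)(O)[C@H]2[C@]23CC[C@@H]([C@@H](O)CC(=C)C(=O)OCC)N2CCCC[C@H]13 | intermediate (not isolated)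
48 | α-methylene-γ-butyrolactone (ring E with exocyclic alkene) | CC[C@@H]1[C@H]2OC(=O)[C@@](C)(O)[C@H]2[C@]23CC[C@@H]([C@@H]4CC(=C)C(=O)O4)N2CCCC[C@H]13 | intermediate
49 | CNP0260919.4 | CC[C@@H]1[C@H]2OC(=O)[C@@](C)(O)[C@H]2[C@]23CC[C@@H]([C@@H]4C[C@H](C)C(=O)O4)N2CCCC[C@H]13 | target

**Step count and risk**

Total: 29 steps. Longest linear sequence: 29 steps (1 to 49); 14, 36 and 45 are bought.

The three steps most likely to fail:

Step 20. The shift may not occur below the temperature at which ketene acetal 30 decomposes, or it may take the concave face. The same ring C bond would then be made by a radical. The ketene acetal, generated as in step 20 from 28, is quenched at −78 °C with N-bromosuccinimide to give the α-bromo lactone F10. Bu3SnH and azobisisobutyronitrile (slow addition, benzene, 80 °C) induce transannular 5-exo-trig cyclisation of the α-acyl radical onto the (Z)-alkene, which after hydrogen transfer gives the cis-fused bicyclic δ-lactone F11. NaSePh (from PhSeSePh and NaBH4, DMF, 100 °C) opens this lactone at its O–CH2 carbon to the selenide acid F12. Oxidation with H2O2 and selenoxide elimination restore the vinyl group and return to the route at 32.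

Step 9. Enamine formation from the hindered aldehyde may be slow, or the catalyst may be overruled by the neighbouring quaternary centre, giving poor facial selectivity at Cβ. Cβ would then be set by an auxiliary. Oxidation of 11 (NaClO2, NaH2PO4, 2-methylbut-2-ene) gives the carboxylic acid F1, which is coupled (pivaloyl chloride, Et3N; lithiated (R)-4-benzyloxazolidin-2-one) to the N-acyl oxazolidinone F2. Its dibutylboron enolate (Bu2BOTf, iPr2NEt) adds to ethyl glyoxylate in an Evans syn-aldol reaction to give the aldol adduct F3, and silylation (TBSOTf, 2,6-lutidine) gives the silyl ether F4. LiSEt displaces the auxiliary to give the S-ethyl thioester F5, and palladium/copper-catalysed acyl Sonogashira coupling with 14 (PdCl2(dppf), CuI, Et3N) gives the ynone F6, the Cα epimer of 17. Reduction and lactonisation as in step 13 lead through the hydroxy ester F7 to the lactone F8, the Cα epimer of 19. Its enolate is 20, so the sequence returns to the route at 21.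

Step 19. Intermolecular esterification (dimers, oligomers) may outrun closure of the strained nine-membered ring. The ring would then be closed at the alkene instead. Acid 25 is esterified with allyl alcohol (EDC·HCl, DMAP, CH2Cl2) to give the allyl ester F9. Ring-closing metathesis with the second-generation Grubbs catalyst (CH2Cl2, 40 °C, high dilution) joins the allyl group to the (Z)-disubstituted alkene, which the nine-membered ring strongly prefers as (Z), and returns to the route at 28.

**Further compounds**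

F1 | step 9 | carboxylic acid from 11 (CH2CO2H arm on Cq) | COc1ccc(COCC[C@]2(CC[C@@H](CO[Si](c3ccccc3)(c4ccccc4)C(C)(C)C)N2C(=O)OC(C)(C)C)CC(=O)O)cc1
F2 | step 9 | N-acyl (R)-4-benzyloxazolidin-2-one of F1 | COc1ccc(COCC[C@]2(CC[C@@H](CO[Si](c3ccccc3)(c4ccccc4)C(C)(C)C)N2C(=O)OC(C)(C)C)CC(=O)N6C(=O)OC[C@H]6Cc7ccccc7)cc1
F3 | step 9 | Evans syn-aldol adduct of F2 with ethyl glyoxylate | COc1ccc(COCC[C@]2(CC[C@@H](CO[Si](c3ccccc3)(c4ccccc4)C(C)(C)C)N2C(=O)OC(C)(C)C)[C@@H](C(=O)N6C(=O)OC[C@H]6Cc7ccccc7)[C@@H](O)C(=O)OCC)cc1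
F4 | step 9 | O-TBS ether of F3 | COc1ccc(COCC[C@]2(CC[C@@H](CO[Si](c3ccccc3)(c4ccccc4)C(C)(C)C)N2C(=O)OC(C)(C)C)[C@@H](C(=O)N6C(=O)OC[C@H]6Cc7ccccc7)[C@@H](O[Si](C)(C)C(C)(C)C)C(=O)OCC)cc1
F5 | step 9 | S-ethyl thioester | COc1ccc(COCC[C@]2(CC[C@@H](CO[Si](c3ccccc3)(c4ccccc4)C(C)(C)C)N2C(=O)OC(C)(C)C)[C@@H](C(=O)SCC)[C@@H](O[Si](C)(C)C(C)(C)C)C(=O)OCC)cc1
F6 | step 9 | ynone, Cα epimer of 17 | COc1ccc(COCC[C@]2(CC[C@@H](CO[Si](c3ccccc3)(c4ccccc4)C(C)(C)C)N2C(=O)OC(C)(C)C)[C@@H](C(=O)C#CCO[Si](C)(C)C(C)(C)C)[C@@H](O[Si](C)(C)C(C)(C)C)C(=O)OCC)cc1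
F7 | step 9 | hydroxy ester, Cα epimer of 18 | COc1ccc(COCC[C@]2(CC[C@@H](CO[Si](c3ccccc3)(c4ccccc4)C(C)(C)C)N2C(=O)OC(C)(C)C)[C@@H]([C@H](O)C#CCO[Si](C)(C)C(C)(C)C)[C@@H](O[Si](C)(C)C(C)(C)C)C(=O)OCC)cc1
F8 | step 9 | lactone, Cα epimer of 19 | COc1ccc(COCC[C@]2(CC[C@@H](CO[Si](c3ccccc3)(c4ccccc4)C(C)(C)C)N2C(=O)OC(C)(C)C)[C@@H]5[C@@H](O[Si](C)(C)C(C)(C)C)C(=O)O[C@@H]5C#CCO[Si](C)(C)C(C)(C)C)cc1
F9 | step 19 | allyl ester of 25 | C=CCOC(=O)C[C@]2(CC[C@@H](CO[Si](c3ccccc3)(c4ccccc4)C(C)(C)C)N2C(=O)OC(C)(C)C)[C@@H]5[C@](C)(O[Si](C)(C)C(C)(C)C)C(=O)O[C@@H]5/C=C\CO[Si](C)(C)C(C)(C)C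
F10 | step 20 | α-bromo derivative of lactone 28 (either epimer at CHBr) | O=C1C(Br)[C@]2(CC[C@@H](CO[Si](c3ccccc3)(c4ccccc4)C(C)(C)C)N2C(=O)OC(C)(C)C)[C@@H]5[C@](C)(O[Si](C)(C)C(C)(C)C)C(=O)O[C@@H]5/C=C\CO1
F11 | step 20 | cis-fused cyclopentane δ-lactone from transannular radical cyclisation | O=C6OCC[C@@H]1[C@H]2OC(=O)[C@@](C)(O[Si](C)(C)C(C)(C)C)[C@H]2[C@@]3(CC[C@@H](CO[Si](c4ccccc4)(c5ccccc5)C(C)(C)C)N3C(=O)OC(C)(C)C)[C@@H]16
F12 | step 20 | 2-(phenylselanyl)ethyl carboxylic acid | c6ccccc6[Se]CC[C@@H]1[C@H]2OC(=O)[C@@](C)(O[Si](C)(C)C(C)(C)C)[C@H]2[C@@]3(CC[C@@H](CO[Si](c4ccccc4)(c5ccccc5)C(C)(C)C)N3C(=O)OC(C)(C)C)[C@@H]1C(=O)O
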